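# Proposed synthesis of CNP0116832.1 by twofold copper-catalysed desymmetrising O-arylation and decarbonylation

## Analysis of the target

Compound 21 is a C2-symmetric dimer of two isoflavans, each a 7-hydroxychroman (benzo ring A fused to pyran ring C) that carries ring B at C3, and the two rings B are joined through one oxygen at C4'. Ring B is 1,2,3,4-tetrasubstituted: C1' is bonded to C3, C2' carries OMe, C3' a free OH and C4' the bridging oxygen. The only stereocentres are the two C3 atoms, both R, and each is a tertiary benzylic CH flanked by the C2 and C4 methylene groups. They lie ten bonds apart and cannot influence each other, so the only relative question is C2-symmetric versus meso. There are four free phenols, two of them in oxidisable 2-methoxy-3-hydroxy-4-aryloxy rings, and C3–H would become acidic in any intermediate with a carbonyl group at C2 or C4. The synthesis is hard for two reasons: the contiguous, differentiated oxygenation of ring B, and a tertiary centre whose two ring arms (C2H2–O and C4H2–aryl) look alike and must be told apart twice, in the same sense, without help from the other half. The strategy rests on the O1–C8a aryl ether bond of ring C: if C3 carries a second hydroxymethyl group beside the one that becomes C2, the two CH2OH arms are enantiotopic, closing O1–C8a with one of them fixes C3 as a quaternary centre, and the spare arm can later be taken off as its aldehyde with retention.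

## Retrosynthetic reasoning

**21 to 20.** The four phenolic O–H bonds are traced back to O–benzyl bonds. One kind of protecting group on all four phenols means a single last operation, and hydrogenolysis is neutral and leaves the diaryl ether, the chroman C–O bonds and both C3 centres alone.

**20 to 19 to 18.** Each C3–H bond is replaced by a C3–CHO and then a C3–CH2OH bond. This brings in a carbon that 21 does not contain, but it makes C3 a quaternary centre that no acid or base can epimerise and that can be created by choosing between two like groups. The forward steps are an alcohol oxidation and a metal-mediated decarbonylation in which hydrogen is delivered from the metal to the carbon that held the formyl group, so that the configuration is kept.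

**18 to 17.** Both O1–C8a bonds are cut. This is the one bond of ring C whose formation turns a symmetric 2,2-disubstituted propane-1,3-diol unit into a chiral ring. Cutting C3–C4 or C3–C1' instead would leave a tertiary centre to be set between two nearly identical methylene arms. The gain is that 17 has no stereocentre, so all stereochemistry arises in one catalytic event per half. The forward reaction needs a chiral copper catalyst that couples one particular hydroxymethyl arm of each diol with the ortho-bromide.

**17 to 16 to 11 and 15.** The four hydroxymethyl groups come from four ester groups, and the two C3–C4 bonds from alkylation of the bis(aryl malonate) 11 with the benzylic bromide 15, two molecules of 15 being consumed for each molecule of 11. The cut is made at C3–C4 because it separates ring A, which carries the halide for the key step, from the ring B core, and because malonate alkylation is the most dependable way to a quaternary carbon with two one-carbon arms. The forward steps are a twofold SN2 alkylation and a hydride reduction that must not touch the aryl bromides.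

**15 to 14 to 13 to 12.** Only functional group changes: bromide from alcohol, alcohol from aldehyde, benzyl ether from phenol.

**11 to 10 to 9.** One ester group of each malonate is removed in a Claisen disconnection, and the arylacetate is traced back to an aryl methyl ketone through a 1,2-aryl shift. The acetyl group thus supplies the future C3 and one of its arms. A formyl group in that position would need a separate one-carbon homologation of several twofold steps.

**9 to 7 to 4.** The two C3'–O bonds are cut. The hydrogen there lies between the methoxy and the aryloxy oxygen and is the most acidic on the ring, so directed metalation with boron-to-oxygen exchange is the natural forward reaction. It is placed on a bis-ketal without stereocentres because the ketone has to be masked against both the organolithium and the peroxide; a free carbonyl group would be attacked by the first and oxidised in a Baeyer–Villiger or Dakin manner by the second.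

**4 to 3 to 1 and 2.** The diaryl ether bond is cut para to the acetyl group, which activates fluoride displacement by a phenoxide. Both rings B and the bridge are in place after the first step, and every later operation is twofold on a symmetric molecule.

## Alternatives that were turned down

**Alternative 1: late twofold oxygenation of ring B.**
- Disconnection and key step: the two C3'–O bonds are cut last. The 3'-deoxy bis-isoflavan A1, with its 7-hydroxyl groups silylated, would be lithiated on both rings B between the methoxy and aryloxy groups, trapped with a borate ester and oxidised to A2; desilylation would finish the synthesis.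
- For: the site is the intrinsically preferred one for metalation on ring B, the 3'-OH never needs a protecting group, and the end is a fluoride desilylation. On the regiochemical logic for ring B this alternative is as strong as the chosen route.
- Against: it leaves open how the two C3 centres of A1 are made, so it adds to the stereochemical problem instead of solving it. A1 also offers the strong base other sites: C8–H of each chroman lies between O1 and the silyloxy group, C5'–H is ortho to the aryloxy oxygen, and the benzylic C4–H2 and C3–H are exposed, deprotonation of the last erasing the stereocentre. A failure would cost the most advanced intermediate.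
- Comparison: the chosen route uses the same oxygenation at step 3, on ketal 4, where no stereocentre and no competing doubly flanked site exist. It pays with two extra benzyl groups.

**Alternative 2: desymmetrising Friedel–Crafts opening of a bis-oxetane.**
- Disconnection and key step: each C4–C4a bond is cut, then O1–C2. A chiral phosphoric acid would activate each oxetane of A3, and resorcinol A4 would attack one of the two enantiotopic ring methylene groups through its C4, giving A5 with the tertiary C3 formed directly and the C2 carbinol set free. Mitsunobu closure and debenzylation would follow.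
- For: no surplus carbon, no stoichiometric rhodium, only two steps after the key step, and ring A needs no protecting group. In atom and step economy after the key step this alternative is clearly stronger.
- Against: enantioselective oxetane openings are established for tethered nucleophiles and for heteroatom nucleophiles; an intermolecular C-alkylation of a free dihydric phenol is not. A4 is ambident (O-alkylation, attack through C2, double alkylation), and the attacked carbon is an unactivated primary centre, so the activation needed would work against selectivity. A3 would be reached from malonate 11 by reduction and ring closure, so nothing is saved before the key step.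
- Comparison: the chosen route offers a key step of a reaction type shown on exactly this substrate class, and a quaternary centre that cannot erode. Its price is the spare carbon and the two steps that remove it.

**Alternative 3: enantioselective 1,2-aryl shift of a bis-chalcone.**
- Disconnection and key step: each C3–C1' bond is cut. A chiral lactate-based aryl-λ3-iodane would activate each enone double bond of A6 in an alcohol solvent; ring B would move from the β- to the α-carbon and the solvent would trap the cation, giving the bis(ketoacetal) A7.
- For: A6 needs only one aldol condensation for its assembly, the whole C6–C3–C6 skeleton is convergent, and the donor-rich ring B is an excellent migrating group. Before the key step this alternative is shorter than the chosen route.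
- Against: the new stereocentre of A7 is a C–H that is benzylic, α to an aryl ketone and α to an acetal, so it enolises readily. Unmasking the acetal gives a β-dicarbonyl unit in which C3 is flattened, or ring closure with loss of the alcohol to a C2=C3 double bond. Even if that is avoided, C4 must be reduced from ketone to methylene and C2 from acetal to ether over several steps with C3 at risk. Two equivalents of a chiral oxidant would act on electron-rich rings and benzyl ethers.
- Comparison: the chosen route is longer before its key step, but its stereocentres are quaternary from the moment they form until the stereoretentive last carbon–carbon cleavage.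

Key step: step 12

## Assumptions

- Compounds 1, 2 and 12 are taken to be commercially available.
- The sense of induction of the diamine cannot be derived from structure alone. Step 12 is to be run with each antipode of the ligand, and the one that leads to the (R,R) series is kept.

## Route

Step 1
Reactants: 1 1-(4-fluoro-2-methoxyphenyl)ethanone; 2 1-(4-hydroxy-2-methoxyphenyl)ethanone
Product: 3 1,1'-[oxybis(2-methoxy-4,1-phenylene)]diethanone
Conditions: K2CO3, DMSO, 120 °C
Reagents that add atoms: none
Why: Nucleophilic aromatic substitution by addition–elimination; the fluoride of 1 is para to the acetyl group, which stabilises the Meisenheimer adduct, and the phenoxide of 2 has no other electrophile, so the symmetric diaryl ether should form without a regiochemical question.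

Step 2
Reactants: 3 1,1'-[oxybis(2-methoxy-4,1-phenylene)]diethanone
Product: 4 2,2'-[oxybis(2-methoxy-4,1-phenylene)]bis(2-methyl-1,3-dioxolane)
Conditions: HOCH2CH2OH, p-TsOH (cat.), toluene, reflux, Dean–Stark; Et3N quench
Reagents that add atoms: ethylene glycol, OCCO
Why: Acid-catalysed ketalisation with azeotropic removal of water; the dioxolane has no acidic hydrogen and is inert to alkyllithium and to alkaline peroxide, which the free ketone is not.

Step 3
Reactants: 4 2,2'-[oxybis(2-methoxy-4,1-phenylene)]bis(2-methyl-1,3-dioxolane)
Product: 7 6,6'-oxybis[2-methoxy-3-(2-methyl-1,3-dioxolan-2-yl)phenol], via dilithio bis-ketal 5 (not isolated), via bis(dimethoxyboryl) bis-ketal 6 (not isolated)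
Conditions: n-BuLi, TMEDA, THF, −20 to 0 °C; B(OMe)3, −78 °C to rt; 30% H2O2, aq NaOH, 0 °C; NH4Cl work-up
Reagents that add atoms: hydrogen peroxide, OO (the two new phenol oxygens); n-butyllithium, CCCC[Li] (lithium of 5 only); trimethyl borate, COB(OC)OC (boron and methoxy groups of 6 only)
Why: Directed ortho-metalation, borylation and oxidation; on each ring the hydrogen between the methoxy and aryloxy oxygens is the most acidic and the only one flanked by two coordinating groups, as in the 2-lithiation of 1,3-dialkoxybenzenes and the 2,2'-dilithiation of diaryl ethers. The aryl group then migrates from boron to oxygen, which places the hydroxyl exactly at C3'.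

Step 4
Reactants: 7 6,6'-oxybis[2-methoxy-3-(2-methyl-1,3-dioxolan-2-yl)phenol]
Product: 9 1,1'-{oxybis[3-(benzyloxy)-2-methoxy-4,1-phenylene]}diethanone, via benzylated bis-ketal 8 (not isolated)
Conditions: BnBr, K2CO3, DMF, 60 °C; then 2 M HCl, THF, rt
Reagents that add atoms: benzyl bromide, BrCc1ccccc1
Why: Williamson etherification of the two phenols, then acid hydrolysis of the ketals in the same flask; benzyl ethers withstand every later step and leave together in the last one.

Step 5
Reactants: 9 1,1'-{oxybis[3-(benzyloxy)-2-methoxy-4,1-phenylene]}diethanone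
Product: 10 dimethyl 2,2'-{oxybis[3-(benzyloxy)-2-methoxy-4,1-phenylene]}diacetate
Conditions: PhI(OAc)2, HC(OMe)3, MeOH, H2SO4 (cat.), 60 °C
Reagents that add atoms: methanol, CO; trimethyl orthoformate, COC(OC)OC
Why: Oxidative 1,2-aryl migration of an aryl methyl ketone with a trivalent iodine reagent, the counterpart of the thallium trinitrate rearrangement; the enol ether formed in situ is attacked by iodine at the methyl carbon, the electron-rich aryl group shifts to that carbon as iodobenzene leaves, and the orthoester so formed gives the methyl ester. The three oxygen donors on the ring favour the shift.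

Step 6
Reactants: 10 dimethyl 2,2'-{oxybis[3-(benzyloxy)-2-methoxy-4,1-phenylene]}diacetate
Product: 11 tetramethyl 2,2'-{oxybis[3-(benzyloxy)-2-methoxy-4,1-phenylene]}dimalonate
Conditions: NaH, (MeO)2CO, THF, reflux; AcOH quench
Reagents that add atoms: dimethyl carbonate, COC(=O)OC
Why: Crossed Claisen condensation of the arylacetate enolates with a carbonate ester, driven to completion by deprotonation of the aryl malonates as they form.

Step 7
Reactants: 12 2-bromo-4-hydroxybenzaldehyde
Product: 13 4-(benzyloxy)-2-bromobenzaldehyde
Conditions: BnBr, K2CO3, DMF, rt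
Reagents that add atoms: benzyl bromide, BrCc1ccccc1
Why: Williamson etherification of a phenol made acidic by the para formyl group.

Step 8
Reactants: 13 4-(benzyloxy)-2-bromobenzaldehyde
Product: 14 [4-(benzyloxy)-2-bromophenyl]methanol
Conditions: NaBH4, MeOH/THF, 0 °C
Reagents that add atoms: none
Why: Borohydride reduction of the aldehyde; aryl bromide and benzyl ether are inert.

Step 9
Reactants: 14 [4-(benzyloxy)-2-bromophenyl]methanol
Product: 15 4-(benzyloxy)-2-bromo-1-(bromomethyl)benzene
Conditions: PBr3, CH2Cl2, 0 °C
Reagents that add atoms: phosphorus tribromide, BrP(Br)Br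
Why: Conversion of a benzylic alcohol into the bromide through its phosphite ester; the para-alkoxy benzylic bromide is reactive and is used promptly.

Step 10
Reactants: 11 tetramethyl 2,2'-{oxybis[3-(benzyloxy)-2-methoxy-4,1-phenylene]}dimalonate; 15 4-(benzyloxy)-2-bromo-1-(bromomethyl)benzene (two molar equivalents are consumed, one for each malonate unit of 11)
Product: 16 tetramethyl 2,2'-{oxybis[3-(benzyloxy)-2-methoxy-4,1-phenylene]}bis{2-[4-(benzyloxy)-2-bromobenzyl]malonate}
Conditions: NaH (2.2 equiv), DMF, 0 °C; then 15 (2.2 equiv), 0 to 40 °C
Reagents that add atoms: 4-(benzyloxy)-2-bromo-1-(bromomethyl)benzene (compound 15, its second molar equivalent, which alkylates the second malonate unit), BrCc1ccc(OCc2ccccc2)cc1Br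
Why: Twofold SN2 alkylation of the two aryl malonate anions of 11, each by one molecule of the reactive benzylic bromide 15, forms both C3–C4 bonds and both quaternary carbons. Each malonate has a single acidic hydrogen, so over-alkylation is excluded, the aryl bromides do not react, and a slight excess of 15 should drive the second alkylation to completion.

Step 11
Reactants: 16 tetramethyl 2,2'-{oxybis[3-(benzyloxy)-2-methoxy-4,1-phenylene]}bis{2-[4-(benzyloxy)-2-bromobenzyl]malonate}
Product: 17 2,2'-{oxybis[3-(benzyloxy)-2-methoxy-4,1-phenylene]}bis{2-[4-(benzyloxy)-2-bromobenzyl]propane-1,3-diol}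
Conditions: LiBH4, MeOH (additive), THF, 0 to 50 °C
Reagents that add atoms: none
Why: Ester reduction with a borohydride that leaves aryl bromides and benzyl ethers untouched; the boron-bound alkoxides formed on the way are less prone to retro-aldol cleavage than free alkali alkoxides. The product is achiral, each quaternary carbon holding two enantiotopic CH2OH groups.

Step 12
Reactants: 17 2,2'-{oxybis[3-(benzyloxy)-2-methoxy-4,1-phenylene]}bis{2-[4-(benzyloxy)-2-bromobenzyl]propane-1,3-diol}
Product: 18 bis{2-(benzyloxy)-4-[(3R)-7-(benzyloxy)-3-(hydroxymethyl)chroman-3-yl]-3-methoxyphenyl} ether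
Conditions: CuI (20 mol %), (1R,2R)-N,N'-dimethylcyclohexane-1,2-diamine or its antipode (40 mol %), Cs2CO3, 1,4-dioxane, 0.05 M, 60 °C
Reagents that add atoms: none
Why: This is an Ullmann-type aryl C–O coupling in its enantioselective desymmetrising form, the closest known case being the cyclisation of 2-substituted 2-(2-halobenzyl)propane-1,3-diols to 3-(hydroxymethyl)chromans with CuI and a chiral 1,2-diamine. Diamine-bound monovalent copper is turned by Cs2CO3 into the alkoxide of one hydroxymethyl group, the neighbouring C–Br bond adds oxidatively to give a seven-membered aryl(alkoxo) complex of trivalent copper, and reductive elimination forms the O1–C8a bond. Each pyran ring is thus closed as a six-membered ring by the tethered oxygen on the aryl carbon, a 6-exo mode with respect to the C–Br bond that is broken, and no other ring size is open to the substrate. Each stereocentre is set by enantiotopic group selection: the two CH2OH arms differ only in the side of the quaternary carbon they occupy relative to ring B and the benzylic methylene, and the C2-symmetric ligand makes the two diastereomeric metallacycles unequal in energy, so the catalyst alone decides the configuration. The two diol units are ten bonds apart and should react independently, so the same preference is expressed twice; a wrong choice at one site ends mainly in the meso diastereomer, which can be separated, and the C2-symmetric product should therefore be enriched beyond the selectivity of a single event. Chemoselectivity lies in the substrate: the only aryl halides are the two ortho-bromobenzyl units, each bromide is meta to the benzyloxy donor and so not deactivated, all phenols are capped, and ring closure outruns intermolecular etherification at this dilution. The quaternary centres cannot epimerise under the basic conditions.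

Step 13
Reactants: 18 bis{2-(benzyloxy)-4-[(3R)-7-(benzyloxy)-3-(hydroxymethyl)chroman-3-yl]-3-methoxyphenyl} ether
Product: 19 bis{2-(benzyloxy)-4-[(3S)-7-(benzyloxy)-3-formylchroman-3-yl]-3-methoxyphenyl} ether
Conditions: Dess–Martin periodinane, NaHCO3, CH2Cl2, 0 °C to rt
Reagents that add atoms: none
Why: Oxidation of the neopentyl-type primary alcohols to aldehydes under buffered, non-acidic conditions; the α-carbon is quaternary, so neither epimerisation nor β-elimination of the aryloxy group is possible. The descriptor changes to S only because the formyl group outranks C2.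

Step 14
Reactants: 19 bis{2-(benzyloxy)-4-[(3S)-7-(benzyloxy)-3-formylchroman-3-yl]-3-methoxyphenyl} ether
Product: 20 bis{2-(benzyloxy)-4-[(3R)-7-(benzyloxy)chroman-3-yl]-3-methoxyphenyl} ether
Conditions: RhCl(PPh3)3 (2.2 equiv), degassed xylene, 130 °C
Reagents that add atoms: none
Why: Tsuji–Wilkinson decarbonylation; the formyl C–H bond adds to monovalent rhodium, CO is extruded from the acyl group onto the metal and the C–H bond is formed by reductive elimination, all on one face, so hydrogen takes the place of the formyl group with retention. The descriptor returns to R by the change in priorities, not by a change in geometry.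

Step 15
Reactants: 20 bis{2-(benzyloxy)-4-[(3R)-7-(benzyloxy)chroman-3-yl]-3-methoxyphenyl} ether
Product: 21 bis{2-hydroxy-4-[(3R)-7-hydroxychroman-3-yl]-3-methoxyphenyl} ether (CNP0116832.1)
Conditions: H2 (1 atm), Pd/C, THF/MeOH, rt
Reagents that add atoms: none
Why: Hydrogenolysis of the four aryl benzyl ethers under neutral conditions; the diaryl ether, the chroman rings and the non-acidic C3–H centres are not affected. The product is handled under inert gas because of the electron-rich phenols.

## Compound list

1 | 1-(4-fluoro-2-methoxyphenyl)ethanone | CC(=O)c1ccc(F)cc1OC | starting material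
2 | 1-(4-hydroxy-2-methoxyphenyl)ethanone | CC(=O)c1ccc(O)cc1OC | starting material
3 | 1,1'-[oxybis(2-methoxy-4,1-phenylene)]diethanone | COc1c(C(C)=O)ccc(Oc2ccc(C(C)=O)c(OC)c2)c1 | intermediate
4 | 2,2'-[oxybis(2-methoxy-4,1-phenylene)]bis(2-methyl-1,3-dioxolane) | COc1c(C2(C)OCCO2)ccc(Oc2ccc(C3(C)OCCO3)c(OC)c2)c1 | intermediate
5 | dilithio bis-ketal: bis[2-lithio-3-methoxy-4-(2-methyl-1,3-dioxolan-2-yl)phenyl] ether | COc1c(C2(C)OCCO2)ccc(Oc2ccc(C3(C)OCCO3)c(OC)c2[Li])c1[Li] | intermediate (not isolated)
6 | bis(dimethoxyboryl) bis-ketal: bis[2-(dimethoxyboryl)-3-methoxy-4-(2-methyl-1,3-dioxolan-2-yl)phenyl] ether | COc1c(C2(C)OCCO2)ccc(Oc2ccc(C3(C)OCCO3)c(OC)c2B(OC)OC)c1B(OC)OC | intermediate (not isolated)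
7 | 6,6'-oxybis[2-methoxy-3-(2-methyl-1,3-dioxolan-2-yl)phenol] | COc1c(C2(C)OCCO2)ccc(Oc2ccc(C3(C)OCCO3)c(OC)c2O)c1O | intermediate
8 | benzylated bis-ketal: bis[2-(benzyloxy)-3-methoxy-4-(2-methyl-1,3-dioxolan-2-yl)phenyl] ether | COc1c(C2(C)OCCO2)ccc(Oc2ccc(C3(C)OCCO3)c(OC)c2OCc2ccccc2)c1OCc1ccccc1 | intermediate (not isolated)
9 | 1,1'-{oxybis[3-(benzyloxy)-2-methoxy-4,1-phenylene]}diethanone | COc1c(C(C)=O)ccc(Oc2ccc(C(C)=O)c(OC)c2OCc2ccccc2)c1OCc1ccccc1 | intermediate
10 | dimethyl 2,2'-{oxybis[3-(benzyloxy)-2-methoxy-4,1-phenylene]}diacetate | COc1c(CC(=O)OC)ccc(Oc2ccc(CC(=O)OC)c(OC)c2OCc2ccccc2)c1OCc1ccccc1 | intermediate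
11 | tetramethyl 2,2'-{oxybis[3-(benzyloxy)-2-methoxy-4,1-phenylene]}dimalonate | COc1c(C(C(=O)OC)C(=O)OC)ccc(Oc2ccc(C(C(=O)OC)C(=O)OC)c(OC)c2OCc2ccccc2)c1OCc1ccccc1 | intermediate
12 | 2-bromo-4-hydroxybenzaldehyde | O=Cc1ccc(O)cc1Br | starting material
13 | 4-(benzyloxy)-2-bromobenzaldehyde | O=Cc1ccc(OCc2ccccc2)cc1Br | intermediate
14 | [4-(benzyloxy)-2-bromophenyl]methanol | OCc1ccc(OCc2ccccc2)cc1Br | intermediate
15 | 4-(benzyloxy)-2-bromo-1-(bromomethyl)benzene | BrCc1ccc(OCc2ccccc2)cc1Br | intermediate
16 | tetramethyl 2,2'-{oxybis[3-(benzyloxy)-2-methoxy-4,1-phenylene]}bis{2-[4-(benzyloxy)-2-bromobenzyl]malonate} | COc1c(C(Cc2ccc(OCc3ccccc3)cc2Br)(C(=O)OC)C(=O)OC)ccc(Oc2ccc(C(Cc3ccc(OCc4ccccc4)cc3Br)(C(=O)OC)C(=O)OC)c(OC)c2OCc2ccccc2)c1OCc1ccccc1 | intermediate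
17 | 2,2'-{oxybis[3-(benzyloxy)-2-methoxy-4,1-phenylene]}bis{2-[4-(benzyloxy)-2-bromobenzyl]propane-1,3-diol} (achiral) | COc1c(C(CO)(CO)Cc2ccc(OCc3ccccc3)cc2Br)ccc(Oc2ccc(C(CO)(CO)Cc3ccc(OCc4ccccc4)cc3Br)c(OC)c2OCc2ccccc2)c1OCc1ccccc1 | intermediate
18 | bis{2-(benzyloxy)-4-[(3R)-7-(benzyloxy)-3-(hydroxymethyl)chroman-3-yl]-3-methoxyphenyl} ether | COc1c([C@]2(CO)COc3cc(OCc4ccccc4)ccc3C2)ccc(Oc2ccc([C@]3(CO)COc4cc(OCc5ccccc5)ccc4C3)c(OC)c2OCc2ccccc2)c1OCc1ccccc1 | intermediate
19 | bis{2-(benzyloxy)-4-[(3S)-7-(benzyloxy)-3-formylchroman-3-yl]-3-methoxyphenyl} ether | COc1c([C@]2(C=O)COc3cc(OCc4ccccc4)ccc3C2)ccc(Oc2ccc([C@]3(C=O)COc4cc(OCc5ccccc5)ccc4C3)c(OC)c2OCc2ccccc2)c1OCc1ccccc1 | intermediate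
20 | bis{2-(benzyloxy)-4-[(3R)-7-(benzyloxy)chroman-3-yl]-3-methoxyphenyl} ether | COc1c([C@@H]2COc3cc(OCc4ccccc4)ccc3C2)ccc(Oc2ccc([C@@H]3COc4cc(OCc5ccccc5)ccc4C3)c(OC)c2OCc2ccccc2)c1OCc1ccccc1 | intermediate
21 | bis{2-hydroxy-4-[(3R)-7-hydroxychroman-3-yl]-3-methoxyphenyl} ether | COc1c([C@@H]2COc3cc(O)ccc3C2)ccc(Oc2ccc([C@@H]3COc4cc(O)ccc4C3)c(OC)c2O)c1O | target

## Step count and least certain steps

Total: 15 steps. Longest linear sequence: 12 steps (steps 1 to 6 and 10 to 15); the branch to bromide 15 has 3 steps (7 to 9).

**Step 12 (key step).** The likeliest failure is poor discrimination between the two hydroxymethyl arms at one or both sites. Ring B with its ortho-methoxy group is bulkier than the aryl groups of simple model diols, and an aryl bromide needs more heat than an iodide, which works against selectivity. A second risk is that the reaction stops after one ring closure. Fallback: the selection is moved to a separate, known acylation and the ring is closed with an achiral catalyst. Setting out from 17, desymmetrising monobenzoylation of each diol with vinyl benzoate and the dinuclear zinc catalyst made from Et2Zn and a ProPhenol ligand should give the bis(monobenzoate) F1. Silylation of the remaining hydroxyl groups (TBDPSCl, imidazole) gives the benzoate silyl ether F2, and methanolysis of the benzoates (K2CO3, MeOH) gives the bis(mono-silyl ether) diol F3. An achiral Ullmann etherification (CuI, 1,10-phenanthroline, Cs2CO3, toluene, 110 °C) closes both pyran rings to the silylated bis-chroman F4, and Bu4NF returns the route to 18. The silyl group is put on before the benzoate is removed because a free hydroxyl group next to the ester would allow 1,3-acyl migration, and with it loss of the stored configuration, under the basic coupling conditions.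

**Step 14.** The likeliest failure is β-hydride elimination from the tertiary alkyl rhodium hydride towards C2 or C4, which would give chromenes, together with slow reaction at the two hindered neopentyl aldehydes. Fallback: the C3 hydrogen is introduced by asymmetric hydrogenation instead. Setting out from 19, Pinnick oxidation (NaClO2, NaH2PO4, 2-methyl-2-butene) gives the diacid F5, and Kochi oxidative decarboxylation (Pb(OAc)4, Cu(OAc)2, pyridine, benzene, 80 °C) gives the bis(2H-chromene) F6, whose C3=C4 double bonds are conjugated with both aryl rings. Hydrogenation with a cationic iridium catalyst carrying a chiral phosphine–oxazoline ligand L ([Ir(cod)L]BArF, H2, CH2Cl2), a known route from 3-aryl-2H-chromenes to isoflavans, returns to 20. The configuration set in step 12 is given up on this detour and set again by the hydrogenation catalyst, which is its cost.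

**Step 3.** The likeliest failure is incomplete second metalation, or metalation next to the aryloxy oxygen only (C5') on one ring, because the first aryllithium lowers the solubility and the acidity of the second ring. Fallback: the oxygen is introduced on the monomer, before the ether bond is made. Setting out from 1, ketalisation gives the fluoro dioxolane F7. Lithiation between fluorine and methoxy (n-BuLi, THF, −78 °C), B(OMe)3 and H2O2 give the fluorophenol F8, and benzylation with acid hydrolysis gives the ketone F9. Half of F9 is converted into the phenol F10 with 2-(methylsulfonyl)ethanol and NaH as a hydroxide surrogate, and SNAr between F10 and F9 (K2CO3, DMSO) returns the route to 9.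

**Step 5.** The likeliest failure is oxidation of the electron-rich rings by the acid-activated trivalent iodine reagent once the deactivating acetyl group is gone, or conversion of only one of the two ketones. Fallback: the same carbon shift without an oxidant for the ring. Setting out from 9, the Willgerodt–Kindler reaction (S8, morpholine, 130 °C) gives the bis(thiomorpholide) F11, hydrolysis (KOH, aqueous EtOH, reflux) gives the diacid F12, and esterification (MeOH, H2SO4 cat.) returns the route to 10.

## Further compounds

F1 | step 12 | bis(monobenzoate) of 17, one CH2OH of each diol benzoylated | COc1c([C@](Cc2ccc(OCc3ccccc3)cc2Br)(CO)COC(=O)c2ccccc2)ccc(Oc2ccc([C@](Cc3ccc(OCc4ccccc4)cc3Br)(CO)COC(=O)c3ccccc3)c(OC)c2OCc2ccccc2)c1OCc1ccccc1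
F2 | step 12 | bis(tert-butyldiphenylsilyl ether) of F1 | COc1c([C@](Cc2ccc(OCc3ccccc3)cc2Br)(CO[Si](c2ccccc2)(c2ccccc2)C(C)(C)C)COC(=O)c2ccccc2)ccc(Oc2ccc([C@](Cc3ccc(OCc4ccccc4)cc3Br)(CO[Si](c3ccccc3)(c3ccccc3)C(C)(C)C)COC(=O)c3ccccc3)c(OC)c2OCc2ccccc2)c1OCc1ccccc1
F3 | step 12 | bis(mono-tert-butyldiphenylsilyl ether) of 17 | COc1c([C@](Cc2ccc(OCc3ccccc3)cc2Br)(CO[Si](c2ccccc2)(c2ccccc2)C(C)(C)C)CO)ccc(Oc2ccc([C@](Cc3ccc(OCc4ccccc4)cc3Br)(CO[Si](c3ccccc3)(c3ccccc3)C(C)(C)C)CO)c(OC)c2OCc2ccccc2)c1OCc1ccccc1
F4 | step 12 | bis(tert-butyldiphenylsilyl ether) of 18 | COc1c([C@]2(CO[Si](c3ccccc3)(c3ccccc3)C(C)(C)C)COc3cc(OCc4ccccc4)ccc3C2)ccc(Oc2ccc([C@]3(CO[Si](c4ccccc4)(c4ccccc4)C(C)(C)C)COc4cc(OCc5ccccc5)ccc4C3)c(OC)c2OCc2ccccc2)c1OCc1ccccc1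
F5 | step 14 | bis{2-(benzyloxy)-4-[(3S)-7-(benzyloxy)-3-carboxychroman-3-yl]-3-methoxyphenyl} ether | COc1c([C@]2(C(=O)O)COc3cc(OCc4ccccc4)ccc3C2)ccc(Oc2ccc([C@]3(C(=O)O)COc4cc(OCc5ccccc5)ccc4C3)c(OC)c2OCc2ccccc2)c1OCc1ccccc1
F6 | step 14 | bis{2-(benzyloxy)-4-[7-(benzyloxy)-2H-chromen-3-yl]-3-methoxyphenyl} ether | COc1c(C2=Cc3ccc(OCc4ccccc4)cc3OC2)ccc(Oc2ccc(C3=Cc4ccc(OCc5ccccc5)cc4OC3)c(OC)c2OCc2ccccc2)c1OCc1ccccc1
F7 | step 3 | 2-(4-fluoro-2-methoxyphenyl)-2-methyl-1,3-dioxolane | CC1(OCCO1)c1ccc(F)cc1OC
F8 | step 3 | 6-fluoro-2-methoxy-3-(2-methyl-1,3-dioxolan-2-yl)phenol | CC1(OCCO1)c1ccc(F)c(O)c1OC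
F9 | step 3 | 1-[3-(benzyloxy)-4-fluoro-2-methoxyphenyl]ethanone | CC(=O)c1ccc(F)c(OCc2ccccc2)c1OC
F10 | step 3 | 1-[3-(benzyloxy)-4-hydroxy-2-methoxyphenyl]ethanone | CC(=O)c1ccc(O)c(OCc2ccccc2)c1OC
F11 | step 5 | 2,2'-{oxybis[3-(benzyloxy)-2-methoxy-4,1-phenylene]}bis[1-(morpholin-4-yl)ethanethione] | COc1c(CC(=S)N2CCOCC2)ccc(Oc2ccc(CC(=S)N3CCOCC3)c(OC)c2OCc2ccccc2)c1OCc1ccccc1
F12 | step 5 | 2,2'-{oxybis[3-(benzyloxy)-2-methoxy-4,1-phenylene]}diacetic acid | COc1c(CC(=O)O)ccc(Oc2ccc(CC(=O)O)c(OC)c2OCc2ccccc2)c1OCc1ccccc1
A1 | alternative 1 | bis{3-methoxy-4-[(3R)-7-(triisopropylsilyloxy)chroman-3-yl]phenyl} ether | COc1c([C@@H]2COc3cc(O[Si](C(C)C)(C(C)C)C(C)C)ccc3C2)ccc(Oc2ccc([C@@H]3COc4cc(O[Si](C(C)C)(C(C)C)C(C)C)ccc4C3)c(OC)c2)c1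
A2 | alternative 1 | 7,7''-bis(triisopropylsilyl) ether of 21 | COc1c([C@@H]2COc3cc(O[Si](C(C)C)(C(C)C)C(C)C)ccc3C2)ccc(Oc2ccc([C@@H]3COc4cc(O[Si](C(C)C)(C(C)C)C(C)C)ccc4C3)c(OC)c2O)c1O
A3 | alternative 2 | bis[2-(benzyloxy)-3-methoxy-4-(oxetan-3-yl)phenyl] ether | COc1c(C2COC2)ccc(Oc2ccc(C3COC3)c(OC)c2OCc2ccccc2)c1OCc1ccccc1
A4 | alternative 2 | resorcinol | Oc1cccc(O)c1
A5 | alternative 2 | bis{2-(benzyloxy)-4-[(2R)-1-(2,4-dihydroxyphenyl)-3-hydroxypropan-2-yl]-3-methoxyphenyl} ether | COc1c([C@@H](Cc2ccc(O)cc2O)CO)ccc(Oc2ccc([C@@H](Cc3ccc(O)cc3O)CO)c(OC)c2OCc2ccccc2)c1OCc1ccccc1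
A6 | alternative 3 | bis-chalcone: bis{2-(benzyloxy)-4-[(E)-3-(2,4-bis(benzyloxy)phenyl)-3-oxoprop-1-enyl]-3-methoxyphenyl} ether | COc1c(/C=C/C(=O)c2ccc(OCc3ccccc3)cc2OCc2ccccc2)ccc(Oc2ccc(/C=C/C(=O)c3ccc(OCc4ccccc4)cc3OCc3ccccc3)c(OC)c2OCc2ccccc2)c1OCc1ccccc1
A7 | alternative 3 | bis{2-(benzyloxy)-4-[(2R)-1-(2,4-bis(benzyloxy)phenyl)-3,3-dimethoxy-1-oxopropan-2-yl]-3-methoxyphenyl} ether | COc1c([C@@H](C(=O)c2ccc(OCc3ccccc3)cc2OCc2ccccc2)C(OC)OC)ccc(Oc2ccc([C@@H](C(=O)c3ccc(OCc4ccccc4)cc3OCc3ccccc3)C(OC)OC)c(OC)c2OCc2ccccc2)c1OCc1ccccc1
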